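If you want to know how much product each of these flasks shows at the end, take the rate at which product first appears and count how many times product can multiply itself in the time given.

    substrate + reagent → product (k1 = 0.010 /M/h, Ea1 = 82.0 kJ/mol)
    substrate + reagent + product → 2 product (k2 = 64 /M²/h, Ea2 = 51.0 kJ/mol)
    reagent + product ⇌ idle adduct, settled at all times (K3 = 20 /M, ΔH3 = −20.0 kJ/mol)
    (constants at 50 °C)

in all of them: substrate 0.050 M; reagent 0.500 equiv; time 40 h

| charge | temperature |
|---|---|
| midnight | 65 °C |
| summer | 50 °C |
| spring | 35 °C |
| dusk | 20 °C |

- the best flask by amount of product, in percent of the substrate charged; "all alike" if 1.5 percentage points covers them all (midnight / summer / spring / dusk / all alike)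
- amount of product at the end, in percent of the substrate charged, midnight
- amount of product at the end, in percent of the substrate charged, summer
- amount of product at the end, in percent of the substrate charged, spring
- amount of product at the end, in percent of the substrate charged, dusk

- what is said of product includes idle adduct
- constants are those at 50 °C; use the activation energies and enthalpies for any other temperature

- With no product yet, the flask has the plain first step, whose rate is its constant times c(substrate) times c(reagent). Reagent starts at 0.0250 M, and it is the limiting reagent, so the charge allows 50.0% of the substrate as product.
- Product then opens the helped step, which is autocatalysis. Bound product does not count there, and the fast balance leaves one part free for every one plus binding constant times c(reagent) parts in total.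
- While the charges stand nearly whole, total product grows by a fixed fraction per hour. Its growth time τ is one plus binding constant times c(reagent), divided by helped constant times c(substrate) times c(reagent). Product at time t is then the plain rate times τ times (e to the power t/τ, less one).
- At dusk, with the constants moved to that temperature, the growth time τ is 181 h, longer than the run, and my reckoning gives 0.0493%.
- In spring τ is 54.1 h, which gives 0.335%. In summer τ is 18.8 h, which gives 3.49%.
- At midnight the plain, helped and binding constants are multiplied by 3.87, 2.32 and 0.719, so τ is 7.32 h. The first answer is 0.0833 M, more than the reagent charge, so it cannot stand.
- Go round again at midnight. Let growth fade as reagent is used, which turns an unchecked amount x into x over (one plus x/c(reagent charged)), and that gives 0.0192 M. Put back in the mean c(substrate) this implies, and the mean c(reagent) in the binding term, while the fade still stands for the loss of reagent in the growth. Then τ becomes 8.14 h, the unchecked amount 0.0430 M, and the yield 31.6%.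
- Counting growth times in the run, my best flask is midnight.
- The forecast named midnight, with 32% at midnight, 3.2% in summer, 0.33% in spring and 0.05% at dusk, holding that “The cooler flasks remain in the slow induction period”.
- The simulation gives midnight as the best flask, with 32.9% at midnight, 3.22% in summer, 0.333% in spring and 0.0492% at dusk.
- At the end of the dusk flask, the half-life of substrate is 2600 d by the plain step and 11000 d by the helped step, so the helped step runs at about a quarter of the plain one. At dusk the flask is still in its induction period, and τ puts that ratio at 0.248.
- Read the dusk flask at 3.0 d instead: the same τ of 181 h gives 0.0973%, and the simulation gives 0.0971%.

(The constants were chosen freely; what happens was integrated by code.)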